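**Retrosynthetic overview**
1. Target 28 ⇐ diene 26: the cis-fused 4,5-epoxide comes last from the C4=C5 alkene (bromohydrin, then closure); before that the C8 methacrylate, the C9 acetate and the 11(13)-methylene (unmasked from an 11-CH2SPh lactone) are installed.
2. Key disconnection: the ten-membered carbocycle (C1–C10) ⇐ eight-membered ketone 15 (ring C2–C9) + methyl propiolate, whose two alkyne carbons (C10 with its CO2Me, and C1) are inserted into the C9–C2 bond (formal [2+2], then cyclobutene fragmentation).
3. Enabling feature: C9 carries oxygen and is flanked by C10, which bears the ester, and then by the C1 methine. This is a masked β-keto ester, so with C9 as a ketone in the eight-membered ring the enol ether C9=C2 is the nucleophile and C9 the acceptor for the propiolate carbons.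
4. Eight-membered ring ⇐ ring-closing metathesis at C4=C5 (cis geometry enforced by ring size) on a trans-4,5-disubstituted γ-lactone; C7 and C8 come from diethyl (S)-malate (anti alkylation), C6 from a Felkin-selective vinyl addition.
5. Order of ring formation: γ-lactone (step 5) → cyclooctene (step 11) → transient cyclobutene, then ten-membered ring (step 13) → oxirane (step 20).

Key step: step 13

Remark: the structure has a cis-fused 4,5-epoxide (C3 and C6 cis; 4R,5S) and a ring-cis C1=C10 enoate; germacrane numbering (C1–C15) and α/β descriptors (C7–C11 bond β) are used for all compounds.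

**Route**

Step 1
Reactants: 1 diethyl (S)-malate; 2 tert-butyl bromoacetate
Product: 3 3-tert-butyl 1,2-diethyl (1S,2R)-1-hydroxypropane-1,2,3-tricarboxylate
Conditions: LiN(iPr)2 (LDA, 2.1 equiv), THF, −78 → −20 °C; then 2, −78 → −15 °C; AcOH quench at −78 °C
Reagents that add atoms: tert-butyl bromoacetate 2, CC(C)(C)OC(=O)CBr
Why: Fráter–Seebach alkylation: the chelated dilithium alkoxide–enolate of the β-hydroxy ester takes the reactive α-bromo ester on the face anti to the oxygen-bearing C8 substituent, which sets C7 (R) anti to the pool-derived C8 (S) and installs C11–C12 at the correct oxidation level.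

Step 2
Reactants: 3
Product: 4 4-tert-butyl 1-ethyl (2R)-2-[(1S)-1,2-dihydroxyethyl]butanedioate
Conditions: BH3·SMe2 (1.05 equiv), NaBH4 (5 mol%), THF, 0 °C → rt; MeOH quench
Reagents that add atoms: none
Why: Hydroxyl-directed borane reduction reduces only the ester α to the free hydroxyl through a five-membered alkoxyborane chelate, so C9 (now CH2OH) is differentiated from the C6 and C12 esters without touching a stereocentre.

Step 3
Reactants: 4
Product: 5 4-tert-butyl 1-ethyl (2R)-2-[(1S)-1,2-bis(tert-butyldimethylsilyloxy)ethyl]butanedioate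
Conditions: tBuMe2SiOTf (2.4 equiv), 2,6-lutidine, CH2Cl2, −78 → 0 °C (crude 4 used at once)
Reagents that add atoms: tert-butyldimethylsilyl triflate, CC(C)(C)[Si](C)(C)OS(=O)(=O)C(F)(F)F
Why: Silyl triflate silylation of both hydroxyls on crude 4 blocks lactonisation of C9–OH onto the C6 ester and makes the C8 ether a non-chelating group for step 5.

Step 4
Reactants: 5
Product: 6 tert-butyl (3R,4S)-4,5-bis(tert-butyldimethylsilyloxy)-3-formylpentanoate
Conditions: iBu2AlH (1.1 equiv), CH2Cl2, −78 °C; Rochelle salt work-up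
Reagents that add atoms: none
Why: Partial ester reduction with iBu2AlH stops at the aluminium hemiacetal at −78 °C and is selective for the ethyl ester over the bulkier tert-butyl ester, giving the C6 aldehyde, which is used at once so that C7 is not epimerised.

Step 5
Reactants: 6
Product: 8 (4S,5R)-4-[(1S)-1,2-bis(tert-butyldimethylsilyloxy)ethyl]-5-ethenyloxolan-2-one (trans-lactone), via hydroxy ester 7 (not isolated)
Conditions: CH2=CHMgBr (1.5 equiv), THF, −78 °C → rt; camphorsulfonic acid (cat.), CH2Cl2, rt to complete lactonisation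
Reagents that add atoms: vinylmagnesium bromide, C=C[Mg]Br
Why: Felkin–Anh addition of the vinyl Grignard reagent anti to the large C8 substituent on C7, reinforced by 1,3-anti induction from the β-silyloxy group (α and β substituents are anti), sets C6, and the alkoxide then closes the γ-lactone on the tert-butyl ester (5-exo-trig acyl substitution) to give the trans-4,5-disubstituted lactone.

Step 6
Reactants: 8
Product: 10 (3S,4S,5R)-4-[(1S)-1,2-bis(tert-butyldimethylsilyloxy)ethyl]-5-ethenyl-3-[(phenylsulfanyl)methyl]oxolan-2-one, via silyl ketene acetal 9 (not isolated)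
Conditions: LiN(iPr)2 (1.1 equiv), THF, −78 °C; Me3SiCl; then PhSCH2Cl, ZnBr2 (10 mol%), CH2Cl2, rt
Reagents that add atoms: chloromethyl phenyl sulfide, ClCSc1ccccc1
Why: Lewis-acid-catalysed alkylation of the O-silyl ketene acetal by the phenylthiomethyl (thionium) cation, a Mukaiyama-type alkylation, puts C13 on C11 as a masked exocyclic methylene; attack anti to the C7 side chain should give the 3,4-trans isomer, but the C11 centre is removed in step 17.

Step 7
Reactants: 10
Product: 11 (3S,4S,5R)-4-[(1S)-1-(tert-butyldimethylsilyloxy)-2-hydroxyethyl]-5-ethenyl-3-[(phenylsulfanyl)methyl]oxolan-2-one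
Conditions: HF·pyridine, pyridine, THF, 0 °C
Reagents that add atoms: none
Why: Fluoride-mediated desilylation is much faster for the primary C9 silyl ether than for the hindered secondary C8 ether, so only C9–OH is released.

Step 8
Reactants: 11
Product: 12 (2S)-2-(tert-butyldimethylsilyloxy)-2-[(2R,3S,4S)-2-ethenyl-5-oxo-4-[(phenylsulfanyl)methyl]oxolan-3-yl]acetaldehyde
Conditions: Dess–Martin periodinane, NaHCO3, CH2Cl2, 0 °C → rt
Reagents that add atoms: none
Why: Dess–Martin oxidation under buffered conditions gives the α-silyloxy aldehyde without epimerising C8 and without oxidising the sulfide.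

Step 9
Reactants: 12
Product: 13 (3S,4S,5R)-4-[(1S)-1-(tert-butyldimethylsilyloxy)-2-hydroxy-5-methylhex-5-en-1-yl]-5-ethenyl-3-[(phenylsulfanyl)methyl]oxolan-2-one (C9 epimers)
Conditions: CH2=C(CH3)CH2CH2MgBr (1.3 equiv, made from 4-bromo-2-methylbut-1-ene and Mg in THF), THF, −78 °C
Reagents that add atoms: (3-methylbut-3-en-1-yl)magnesium bromide, C=C(C)CC[Mg]Br
Why: Grignard addition to the aldehyde is chemoselective over the lactone at −78 °C and attaches C2–C4 with C15 and the second metathesis olefin; the new C9 carbinol centre forms as a mixture that is oxidised away in step 10.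

Step 10
Reactants: 13
Product: 14 (3S,4S,5R)-4-[(1S)-1-(tert-butyldimethylsilyloxy)-5-methyl-2-oxohex-5-en-1-yl]-5-ethenyl-3-[(phenylsulfanyl)methyl]oxolan-2-one
Conditions: Dess–Martin periodinane, NaHCO3, CH2Cl2, rt
Reagents that add atoms: none
Why: Dess–Martin oxidation converges both C9 epimers on the ketone that later serves as enol precursor and ring-expansion site.

Step 11
Reactants: 14
Product: 15 eight-membered ketone (4Z)-8β-(tert-butyldimethylsilyloxy)-4-methyl-9-oxo-13-(phenylsulfanyl)cyclooct-4-eno-6α,12-olide (ring atoms C2–C9; lactone trans-fused at C6/C7)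
Conditions: second-generation Grubbs catalyst (H2IMes)(PCy3)Cl2Ru=CHPh (10 mol%), toluene (1 mM), 80 °C
Reagents that add atoms: none
Why: Ring-closing olefin metathesis between the C5 vinyl group and the 1,1-disubstituted C4 olefin at high dilution closes the eight-membered ring C2–C9, in which the new trisubstituted C4=C5 bond can only be cis (Z), the geometry the target epoxide requires.

Step 12
Reactants: 15
Product: 16 C9 trimethylsilyl enol ether of 15 (C9=C2 double bond)
Conditions: LiN(iPr)2 (1.05 equiv), Me3SiCl (in situ quench), THF, −78 °C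
Reagents that add atoms: chlorotrimethylsilane, C[Si](C)(C)Cl
Why: Kinetic deprotonation with internal silyl quench removes a proton from the unhindered C2 methylene rather than from the silyloxy-bearing C8 methine or the hindered lactone α-position, giving the regiodefined C9=C2 silyl enol ether.

Step 13
Reactants: 16; 17 methyl propiolate
Product: 19 ten-membered β-keto ester methyl 8β-(tert-butyldimethylsilyloxy)-9-oxo-13-(phenylsulfanyl)germacra-1Z,4Z-dien-6α,12-olid-14-oate (C10 configuration labile), via silyloxycyclobutene 18 (not isolated)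
Conditions: TiCl4 (1.1 equiv), CH2Cl2, −78 °C; then Et3N·3HF, THF, −78 → 0 °C
Reagents that add atoms: methyl propiolate 17, C#CC(=O)OC
Why: TiCl4-activated methyl propiolate is attacked at its β-carbon by C2 of the silyl enol ether (Mukaiyama–Michael addition) and the resulting allenoate closes onto the C9 silyloxocarbenium ion to give the cis-fused 1-silyloxybicyclo[6.2.0]dec-9-ene 18, a formal [2+2] cycloaddition; fluoride then frees the C9 alkoxide, which cleaves the shared C9–C2 bond by retro-aldol fragmentation, so that C10 with its ester and C1 stand between C9 and C2 and the eight-membered ring has become the ten-membered ring. The closest known reaction type is the two-carbon ring expansion of cyclic ketones through the [2+2] adducts of their enamines or silyl enol ethers with propiolates, as used to turn cyclooctanone into cyclodecane derivatives. The only ring closed is the cyclobutene (4-exo-trig attack of the allenoate carbon on the oxocarbenium carbon); the ten-membered ring is not made by cyclisation but by cleavage of the zero-atom bridge of the bicycle, and the C9–C2 bond breaks rather than C9–C10 because only that cleavage gives the stabilised β-keto ester dienolate and releases the cyclobutene strain. No stereocentre of the target is created: C9 and C2 of 18 are transient, C10 of 19 is a labile β-keto ester centre, the C1=C2 geometry is erased in step 15, and C6, C7, C8 and C11 are untouched. The step needs regioselectivity (C2 versus C8) and chemoselectivity (enol ether versus the C4=C5 alkene, lactone and silyl ether); the first is fixed by the regiodefined enol ether from step 12 and the second by the far higher nucleophilicity of the silyl enol ether at −78 °C.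

Step 14
Reactants: 19
Product: 20 methyl 8β-(tert-butyldimethylsilyloxy)-9α-hydroxy-13-(phenylsulfanyl)germacra-1Z,4Z-dien-6α,12-olid-14-oate (9S; C10 epimers)
Conditions: NaBH4, CeCl3·7H2O, MeOH, −40 °C
Reagents that add atoms: none
Why: Luche reduction is 1,2-selective for the C9 ketone of the keto tautomer; hydride is expected to add anti to the C8–O bond (Felkin–Anh polar model) from the ring periphery, giving the 8,9-syn (9S) alcohol, while the labile C10 centre is removed in step 15.

Step 15
Reactants: 20
Product: 21 methyl 8β-(tert-butyldimethylsilyloxy)-9α-hydroxy-13-(phenylsulfanyl)germacra-1(10)E,4Z-dien-6α,12-olid-14-oate (both ring double bonds cis within the ring)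
Conditions: DBU (1.0 equiv), CH2Cl2, rt → 40 °C
Reagents that add atoms: none
Why: Base-mediated isomerisation of the β,γ-unsaturated ester into conjugation (C10 deprotonation to the dienolate, reprotonation at C2) moves the double bond to C10=C1; under thermodynamic control the ring-cis trisubstituted enoate should result, and the free C9 hydroxyl is too poor a leaving group for β-elimination.

Step 16
Reactants: 21
Product: 22 methyl 9α-acetoxy-8β-(tert-butyldimethylsilyloxy)-13-(phenylsulfanyl)germacra-1(10)E,4Z-dien-6α,12-olid-14-oate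
Conditions: Ac2O, DMAP (cat.), pyridine, CH2Cl2, 0 °C → rt
Reagents that add atoms: acetic anhydride, CC(=O)OC(C)=O
Why: DMAP-catalysed acetylation of the only free hydroxyl installs the C9 acetate.

Step 17
Reactants: 22
Product: 24 methyl 9α-acetoxy-8β-(tert-butyldimethylsilyloxy)germacra-1(10)E,4Z,11(13)-trien-6α,12-olid-14-oate, via sulfoxide 23 (not isolated)
Conditions: NaIO4, MeOH/H2O, 0 °C → rt; then crude sulfoxide, CaCO3, toluene, 90–110 °C
Reagents that add atoms: none
Why: Periodate oxidises the sulfide selectively to the sulfoxide, whose thermal syn-elimination (sulfoxide pyrolysis) can only take the C11 hydrogen and so unveils the 11(13)-exocyclic methylene of the lactone.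

Step 18
Reactants: 24
Product: 25 methyl 9α-acetoxy-8β-hydroxygermacra-1(10)E,4Z,11(13)-trien-6α,12-olid-14-oate
Conditions: HF·pyridine, pyridine, THF, 0 °C → rt
Reagents that add atoms: none
Why: Buffered HF·pyridine cleaves the remaining secondary silyl ether, and the mildly acidic medium disfavours acetyl migration from O9 to O8 and translactonisation.

Step 19
Reactants: 25
Product: 26 methyl 9α-acetoxy-8β-(2-methylprop-2-enoyloxy)germacra-1(10)E,4Z,11(13)-trien-6α,12-olid-14-oate
Conditions: methacrylic anhydride, DMAP, Et3N, CH2Cl2, 0 °C → rt (BHT as inhibitor)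
Reagents that add atoms: methacrylic anhydride, C=C(C)C(=O)OC(=O)C(C)=C
Why: DMAP-catalysed acylation with the anhydride esterifies the C8 hydroxyl, run directly after step 18 to forestall acyl migration.

Step 20
Reactants: 26
Product: 28 target methyl (4R,5S,6S,7R,8S,9S)-9α-acetoxy-4α,5α-epoxy-8β-(2-methylprop-2-enoyloxy)germacra-1(10)E,11(13)-dien-6α,12-olid-14-oate, via bromohydrin 27 (not isolated)
Conditions: N-bromosuccinimide (1.1 equiv), DME/H2O, 0 °C; then Ag2O, DME, rt
Reagents that add atoms: water, O
Why: Halohydrin route to the epoxide: bromonium ion formation on the more exposed outer face of the only electron-rich alkene (C4=C5), Markovnikov anti opening by water at C4 and silver-assisted closure with inversion at C5 place the oxirane oxygen on the face opposite to bromine, which is expected to be the face syn to the C6 lactone oxygen (4R,5S), the face that direct peracid attack on medium-ring allylic ethers does not reach.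

**Compound list**
1 | diethyl (S)-malate | CCOC(=O)C[C@H](O)C(=O)OCC | starting material
2 | tert-butyl bromoacetate | CC(C)(C)OC(=O)CBr | starting material
3 | 3-tert-butyl 1,2-diethyl (1S,2R)-1-hydroxypropane-1,2,3-tricarboxylate | CCOC(=O)[C@H](CC(=O)OC(C)(C)C)[C@H](O)C(=O)OCC | intermediate
4 | 4-tert-butyl 1-ethyl (2R)-2-[(1S)-1,2-dihydroxyethyl]butanedioate | CCOC(=O)[C@H](CC(=O)OC(C)(C)C)[C@H](O)CO | intermediate
5 | 4-tert-butyl 1-ethyl (2R)-2-[(1S)-1,2-bis(tert-butyldimethylsilyloxy)ethyl]butanedioate | CCOC(=O)[C@H](CC(=O)OC(C)(C)C)[C@H](O[Si](C)(C)C(C)(C)C)CO[Si](C)(C)C(C)(C)C | intermediate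
6 | tert-butyl (3R,4S)-4,5-bis(tert-butyldimethylsilyloxy)-3-formylpentanoate | O=C[C@H](CC(=O)OC(C)(C)C)[C@H](O[Si](C)(C)C(C)(C)C)CO[Si](C)(C)C(C)(C)C | intermediate
7 | tert-butyl (3S,4R)-3-[(1S)-1,2-bis(tert-butyldimethylsilyloxy)ethyl]-4-hydroxyhex-5-enoate | C=C[C@@H](O)[C@H](CC(=O)OC(C)(C)C)[C@H](O[Si](C)(C)C(C)(C)C)CO[Si](C)(C)C(C)(C)C | intermediate
8 | (4S,5R)-4-[(1S)-1,2-bis(tert-butyldimethylsilyloxy)ethyl]-5-ethenyloxolan-2-one | C=C[C@H]1OC(=O)C[C@@H]1[C@H](O[Si](C)(C)C(C)(C)C)CO[Si](C)(C)C(C)(C)C | intermediate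
9 | O-trimethylsilyl ketene acetal of 8 (2-trimethylsilyloxy-4,5-dihydrofuran) | C=C[C@H]1OC(O[Si](C)(C)C)=C[C@@H]1[C@H](O[Si](C)(C)C(C)(C)C)CO[Si](C)(C)C(C)(C)C | intermediate
10 | (3S,4S,5R)-4-[(1S)-1,2-bis(tert-butyldimethylsilyloxy)ethyl]-5-ethenyl-3-[(phenylsulfanyl)methyl]oxolan-2-one | C=C[C@H]1OC(=O)[C@@H](CSc2ccccc2)[C@@H]1[C@H](O[Si](C)(C)C(C)(C)C)CO[Si](C)(C)C(C)(C)C | intermediate
11 | (3S,4S,5R)-4-[(1S)-1-(tert-butyldimethylsilyloxy)-2-hydroxyethyl]-5-ethenyl-3-[(phenylsulfanyl)methyl]oxolan-2-one | C=C[C@H]1OC(=O)[C@@H](CSc2ccccc2)[C@@H]1[C@H](O[Si](C)(C)C(C)(C)C)CO | intermediate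
12 | (2S)-2-(tert-butyldimethylsilyloxy)-2-[(2R,3S,4S)-2-ethenyl-5-oxo-4-[(phenylsulfanyl)methyl]oxolan-3-yl]acetaldehyde | C=C[C@H]1OC(=O)[C@@H](CSc2ccccc2)[C@@H]1[C@H](O[Si](C)(C)C(C)(C)C)C=O | intermediate
13 | (3S,4S,5R)-4-[(1S)-1-(tert-butyldimethylsilyloxy)-2-hydroxy-5-methylhex-5-en-1-yl]-5-ethenyl-3-[(phenylsulfanyl)methyl]oxolan-2-one (C9 epimers) | C=C[C@H]1OC(=O)[C@@H](CSc2ccccc2)[C@@H]1[C@H](O[Si](C)(C)C(C)(C)C)C(O)CCC(C)=C | intermediate
14 | (3S,4S,5R)-4-[(1S)-1-(tert-butyldimethylsilyloxy)-5-methyl-2-oxohex-5-en-1-yl]-5-ethenyl-3-[(phenylsulfanyl)methyl]oxolan-2-one | C=C[C@H]1OC(=O)[C@@H](CSc2ccccc2)[C@@H]1[C@H](O[Si](C)(C)C(C)(C)C)C(=O)CCC(C)=C | intermediate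
15 | (4Z)-8β-(tert-butyldimethylsilyloxy)-4-methyl-9-oxo-13-(phenylsulfanyl)cyclooct-4-eno-6α,12-olide (ring C2–C9, trans-fused lactone) | C/C1=C/[C@H]2OC(=O)[C@@H](CSc3ccccc3)[C@@H]2[C@H](O[Si](C)(C)C(C)(C)C)C(=O)CC1 | intermediate
16 | C9 trimethylsilyl enol ether of 15 (C9=C2) | C/C1=C/[C@H]2OC(=O)[C@@H](CSc3ccccc3)[C@@H]2[C@H](O[Si](C)(C)C(C)(C)C)/C(O[Si](C)(C)C)=C\C1 | intermediate
17 | methyl propiolate | C#CC(=O)OC | starting material
18 | cis-fused 1-(trimethylsilyloxy)bicyclo[6.2.0]dec-9-ene-10-carboxylate adduct (cyclobutene C9–C10=C1–C2; configuration at C9 and C2 inconsequential) | C/C1=C/[C@H]2OC(=O)[C@@H](CSc3ccccc3)[C@@H]2[C@H](O[Si](C)(C)C(C)(C)C)C4(O[Si](C)(C)C)C(C(=O)OC)=CC4C1 | intermediate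
19 | methyl 8β-(tert-butyldimethylsilyloxy)-9-oxo-13-(phenylsulfanyl)germacra-1Z,4Z-dien-6α,12-olid-14-oate (keto form; C10 labile) | C/C1=C/[C@H]2OC(=O)[C@@H](CSc3ccccc3)[C@@H]2[C@H](O[Si](C)(C)C(C)(C)C)C(=O)C(C(=O)OC)/C=C\C1 | intermediate
20 | methyl 8β-(tert-butyldimethylsilyloxy)-9α-hydroxy-13-(phenylsulfanyl)germacra-1Z,4Z-dien-6α,12-olid-14-oate (C10 epimers) | C/C1=C/[C@H]2OC(=O)[C@@H](CSc3ccccc3)[C@@H]2[C@H](O[Si](C)(C)C(C)(C)C)[C@@H](O)C(C(=O)OC)/C=C\C1 | intermediate
21 | methyl 8β-(tert-butyldimethylsilyloxy)-9α-hydroxy-13-(phenylsulfanyl)germacra-1(10)E,4Z-dien-6α,12-olid-14-oate | C/C1=C/[C@H]2OC(=O)[C@@H](CSc3ccccc3)[C@@H]2[C@H](O[Si](C)(C)C(C)(C)C)[C@@H](O)/C(C(=O)OC)=C\CC1 | intermediate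
22 | methyl 9α-acetoxy-8β-(tert-butyldimethylsilyloxy)-13-(phenylsulfanyl)germacra-1(10)E,4Z-dien-6α,12-olid-14-oate | C/C1=C/[C@H]2OC(=O)[C@@H](CSc3ccccc3)[C@@H]2[C@H](O[Si](C)(C)C(C)(C)C)[C@@H](OC(C)=O)/C(C(=O)OC)=C\CC1 | intermediate
23 | 13-(phenylsulfinyl) analogue of 22 (sulfoxide, both configurations at sulfur) | C/C1=C/[C@H]2OC(=O)[C@@H](CS(=O)c3ccccc3)[C@@H]2[C@H](O[Si](C)(C)C(C)(C)C)[C@@H](OC(C)=O)/C(C(=O)OC)=C\CC1 | intermediate
24 | methyl 9α-acetoxy-8β-(tert-butyldimethylsilyloxy)germacra-1(10)E,4Z,11(13)-trien-6α,12-olid-14-oate | C/C1=C/[C@H]2OC(=O)C(=C)[C@@H]2[C@H](O[Si](C)(C)C(C)(C)C)[C@@H](OC(C)=O)/C(C(=O)OC)=C\CC1 | intermediate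
25 | methyl 9α-acetoxy-8β-hydroxygermacra-1(10)E,4Z,11(13)-trien-6α,12-olid-14-oate | C/C1=C/[C@H]2OC(=O)C(=C)[C@@H]2[C@H](O)[C@@H](OC(C)=O)/C(C(=O)OC)=C\CC1 | intermediate
26 | methyl 9α-acetoxy-8β-(2-methylprop-2-enoyloxy)germacra-1(10)E,4Z,11(13)-trien-6α,12-olid-14-oate | C/C1=C/[C@H]2OC(=O)C(=C)[C@@H]2[C@H](OC(=O)C(C)=C)[C@@H](OC(C)=O)/C(C(=O)OC)=C\CC1 | intermediate
27 | 5β-bromo-4α-hydroxy-4,5-dihydro derivative of 26 (bromohydrin) | C[C@]1(O)[C@H](Br)[C@H]2OC(=O)C(=C)[C@@H]2[C@H](OC(=O)C(C)=C)[C@@H](OC(C)=O)/C(C(=O)OC)=C\CC1 | intermediate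
28 | methyl (4R,5S,6S,7R,8S,9S)-9α-acetoxy-4α,5α-epoxy-8β-(2-methylprop-2-enoyloxy)germacra-1(10)E,11(13)-dien-6α,12-olid-14-oate (CNP0153978.8) | C=C(C)C(=O)O[C@H]1[C@H]2C(=C)C(=O)O[C@@H]2[C@@H]2O[C@]2(C)CC/C=C(/C(=O)OC)[C@@H]1OC(C)=O | target

**Step count and risks**
Total step count: 20. Longest linear sequence: 20 steps (the route is fully linear from 1).

Steps most likely to fail:

1. Step 13 (key step). The Lewis acid may divert the silyl enol ether into open-chain Mukaiyama–Michael products (silyl loss before the four-membered ring closes). It may also promote transannular attack of the C4=C5 alkene on the C9 oxocarbenium ion, or simply cleave the enol ether back to the ketone. Fallback (thermal, amine-based variant of the same two-carbon insertion): setting out from ketone 15, condensation with pyrrolidine (TiCl4, excess pyrrolidine, 0 °C) should give the less substituted C9 pyrrolidine enamine F1. F1 and methyl propiolate 17 in diethyl ether at 25–35 °C should form the aminocyclobutene F2, which opens by conrotatory 4π-electrocyclic ring opening to the ten-membered dienamino ester F3. Hydrolysis of F3 with aqueous acetic acid comes back to the route at β-keto ester 19.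

2. Step 15. The equilibrium between the deconjugated and the conjugated ester may be unfavourable in the ten-membered ring, or the dienolate may fragment by retro-aldol cleavage of the C9–C10 bond. Fallback (dehydrogenation instead of isomerisation): setting out from 19, diimide (KO2CN=NCO2K, AcOH) should saturate the disubstituted C1=C2 bond in preference to the trisubstituted C4=C5 bond and give the saturated β-keto ester F4. Selenenylation at C10 (PhSeCl, pyridine, 0 °C) gives the α-phenylselanyl β-keto ester F5, and oxidation (H2O2, 1.1 equiv, 0 °C) gives the selenoxide F6. Syn-elimination of F6 towards C1 gives the alkylidene β-keto ester F7, and Luche reduction of F7 (NaBH4, CeCl3·7H2O) comes back to the route at allylic alcohol 21.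

3. Step 20. The facial course of bromonium formation, or of its opening by water, may be the reverse of that assumed, because the conformation of the ten-membered ring is not known; the tertiary bromohydrin may also close sluggishly. Fallback: setting out from 26, direct syn oxygen transfer to the C4=C5 bond from a peracid (m-chloroperbenzoic acid, NaHCO3, CH2Cl2, 0 °C) or from dimethyldioxirane delivers oxygen to the face that bromine would occupy. This gives the complementary facial outcome and comes back to the route at 28 without any new intermediate.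

Further compounds
F1 | step 13 | C9 pyrrolidine enamine of 15 (C9=C2) | C/C1=C/[C@H]2OC(=O)[C@@H](CSc3ccccc3)[C@@H]2[C@H](O[Si](C)(C)C(C)(C)C)/C(N3CCCC3)=C\C1
F2 | step 13 | aminocyclobutene adduct, 1-(pyrrolidin-1-yl)bicyclo[6.2.0]dec-9-ene-10-carboxylate analogue of 18 | C/C1=C/[C@H]2OC(=O)[C@@H](CSc3ccccc3)[C@@H]2[C@H](O[Si](C)(C)C(C)(C)C)C4(N3CCCC3)C(C(=O)OC)=CC4C1
F3 | step 13 | ten-membered dienamino ester, methyl 9-(pyrrolidin-1-yl)germacra-1,4,9-trien-6α,12-olid-14-oate analogue (cis,trans-diene, geometry not fixed in the SMILES) | C/C1=C/[C@H]2OC(=O)[C@@H](CSc3ccccc3)[C@@H]2[C@H](O[Si](C)(C)C(C)(C)C)C(N3CCCC3)=C(C(=O)OC)C=CC1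
F4 | step 15 | saturated β-keto ester, 1,2-dihydro-19 | C/C1=C/[C@H]2OC(=O)[C@@H](CSc3ccccc3)[C@@H]2[C@H](O[Si](C)(C)C(C)(C)C)C(=O)C(C(=O)OC)CCC1
F5 | step 15 | 10-(phenylselanyl) derivative of F4 | C/C1=C/[C@H]2OC(=O)[C@@H](CSc3ccccc3)[C@@H]2[C@H](O[Si](C)(C)C(C)(C)C)C(=O)C([Se]c3ccccc3)(C(=O)OC)CCC1
F6 | step 15 | selenoxide of F5 | C/C1=C/[C@H]2OC(=O)[C@@H](CSc3ccccc3)[C@@H]2[C@H](O[Si](C)(C)C(C)(C)C)C(=O)C([Se](=O)c3ccccc3)(C(=O)OC)CCC1
F7 | step 15 | alkylidene β-keto ester, methyl 8β-(tert-butyldimethylsilyloxy)-9-oxo-13-(phenylsulfanyl)germacra-1(10),4Z-dien-6α,12-olid-14-oate (ring-cis C10=C1) | C/C1=C/[C@H]2OC(=O)[C@@H](CSc3ccccc3)[C@@H]2[C@H](O[Si](C)(C)C(C)(C)C)C(=O)/C(C(=O)OC)=C\CC1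
F0 | step 20 | none | none
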